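**Plan**

1. Retrosynthesis first cuts the two C–CH2 bonds of the methylene bridge (retro-Michael, retro-Mannich), giving acetylfilicinic acid (ring B), butyrylfilicinic acid (ring A) and a one-carbon iminium unit.
2. Each ring is then cut at two bonds: in ring B the bond from the ring C=O to the acetyl-bearing carbon, and the bond from the bridge-bearing carbon to the C(OH) next to C(CH3)2. This leads back to dimethyl 2,2-dimethylmalonate and acetylacetone; ring A leads back likewise to heptane-2,4-dione.
3. The enabling feature: in each ring the quaternary C(CH3)2 carbon sits between two oxygenated ring carbons, a dimethylmalonyl 1,3-dielectrophile that cannot enolise. The other three ring carbons, C(acyl)–C(OH)–C(bridge), are C3–C2–C1 of a β-diketone 1,3-dianion, so each ring is a [3+3] Claisen–Dieckmann cyclocondensation that copies polyketide ring formation with the C-methyl groups already in place.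
4. Forward order: ring B (step 1), heptane-2,4-dione by γ-ethylation of acetylacetone (step 2), ring A by the same annulation (step 3), a Mannich handle on ring A (step 4), and joining of the two rings by elimination and Michael addition (step 5).
5. Stereochemistry: the target has no stereocentre and no stereogenic double bond, so nothing has to be set.

Key step: step 1

Remark: all ring compounds are written in the enol tautomer that matches the target SMILES; the tautomers of these β-triketones are in rapid equilibrium.

**Route**

Step 1
Reactants: 1 acetylacetone (pentane-2,4-dione); 2 dimethyl 2,2-dimethylmalonate
Product: 4 acetylfilicinic acid (2-acetyl-3,5-dihydroxy-6,6-dimethylcyclohexa-2,4-dien-1-one), via triketo ester 3 (not isolated)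
Conditions: 1 (1.3 equiv), NaH (6 equiv), DME, reflux, slow addition of 2 (1.0 equiv); then 2 M HCl, 0 °C
Reagents that add atoms: none
Why: Excess NaH turns 1 into its sodium enolate and, at reflux, into a low stationary concentration of the 1,3-dianion, whose terminal carbon attacks one ester group of 2 (first new bond, former methyl carbon of 1 to an ester carbon) to give the sodium polyenolate of triketo ester 3; the doubly activated C6 of 3 (former C3 of 1) then attacks the second ester group in an intramolecular Claisen (Dieckmann) condensation (second new bond), and the sequence ends in the stable sodium polyenolate of 4. The closest known reaction types are the NaH-mediated terminal acylation of β-diketones with esters to 1,3,5-triketones, the base-induced Claisen cyclisation of 3,5,7-triketo esters to acylphloroglucinols and the classical Claisen–Dieckmann self-condensation of malonic esters to phloroglucinol carboxylates, run here as one [3+3] cyclocondensation. Ring B closes in a 6-exo-trig mode (enolate carbon onto the ester carbonyl, allowed as enolexo or enolendo), helped by the Thorpe–Ingold effect of the gem-dimethyl group. No stereocentre is formed. The step needs C-acylation and not O-acylation, Claisen and not aldol closure, and cyclisation and not a second intermolecular acylation: ester electrophiles keep each acylation reversible until the carbocycle is trapped as its polyanion, the ester of 3 is insulated from the enolate system by the quaternary carbon and so is the only unconjugated carbonyl, 2 can neither enolise nor self-condense, slow addition of 2 to an excess of 1 disfavours double acylation, and the symmetry of 1 makes both termini equivalent.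

Step 2
Reactants: 1 acetylacetone
Product: 5 heptane-2,4-dione
Conditions: NaH (1.1 equiv), THF, 0 °C; n-BuLi (1.05 equiv), 0 °C; EtI (1.0 equiv), 0 °C to rt; then dilute HCl
Reagents that add atoms: iodoethane, CCI
Why: γ-Alkylation of a β-diketone 1,3-dianion: the terminal carbanion is far more basic and nucleophilic than the central enolate, so one equivalent of the primary iodide should alkylate only the methyl terminus by SN2 substitution.

Step 3
Reactants: 5 heptane-2,4-dione; 2 dimethyl 2,2-dimethylmalonate
Product: 7 butyrylfilicinic acid (2-butanoyl-3,5-dihydroxy-6,6-dimethylcyclohexa-2,4-dien-1-one), via triketo ester 6 (not isolated)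
Conditions: 5 (1.2 equiv), NaH (6 equiv), DME, reflux, slow addition of 2 (1.0 equiv); then 2 M HCl, 0 °C
Reagents that add atoms: none
Why: The same tandem Claisen–Dieckmann [3+3] cyclocondensation as in step 1; ionisation and acylation of 5 at the C1 methyl, favoured over the more hindered C5 methylene (primary over secondary carbanion), should leave the propyl group in the side chain, and ring A closes 6-exo-trig through C3 to the sodium polyenolate of 7.

Step 4
Reactants: 7 butyrylfilicinic acid
Product: 8 Mannich base (2-butanoyl-4-[(dimethylamino)methyl]-3,5-dihydroxy-6,6-dimethylcyclohexa-2,4-dien-1-one, expected as its zwitterion)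
Conditions: Me2NCH2NMe2 (1.5 equiv), MeCN, 0 °C to rt; volatiles removed in vacuo, crude solid used directly
Reagents that add atoms: N,N,N′,N′-tetramethylmethanediamine, CN(C)CN(C)C
Why: Mannich reaction: the strongly acidic enol of 7 protonates the aminal and releases the N,N-dimethylmethyleneiminium ion, which is attacked by the only unsubstituted nucleophilic ring carbon (between the two enolic carbons of ring A), and the amine-rich medium should return any eliminated material to 8 instead of letting free 7 add to it.

Step 5
Reactants: 8 Mannich base; 4 acetylfilicinic acid
Product: 10 albaspidin AB, via methylidene trione 9 (not isolated)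
Conditions: 8 added in portions to 4 (1.2 equiv), MeCN, 50 °C, N2; then 1 M HCl wash
Reagents that add atoms: none
Why: Elimination then Michael addition: E1cB loss of dimethylamine from the zwitterion gives the transient 4-methylidene trione 9 (an ortho-quinone methide analogue), which is captured at its exocyclic carbon by the single free enolic ring carbon of 4, and the mild, base-poor medium should limit retro-Michael exchange of the two halves.

**Compound list**

1 | acetylacetone (pentane-2,4-dione) | CC(=O)CC(C)=O | starting material
2 | dimethyl 2,2-dimethylmalonate | COC(=O)C(C)(C)C(=O)OC | starting material
3 | methyl 2,2-dimethyl-3,5,7-trioxooctanoate (present as its sodium polyenolate) | COC(=O)C(C)(C)C(=O)CC(=O)CC(C)=O | intermediate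
4 | acetylfilicinic acid (2-acetyl-3,5-dihydroxy-6,6-dimethylcyclohexa-2,4-dien-1-one) | CC(=O)C1=C(O)C=C(O)C(C)(C)C1=O | intermediate
5 | heptane-2,4-dione | CCCC(=O)CC(C)=O | intermediate
6 | methyl 2,2-dimethyl-3,5,7-trioxodecanoate (present as its sodium polyenolate) | COC(=O)C(C)(C)C(=O)CC(=O)CC(=O)CCC | intermediate
7 | butyrylfilicinic acid (2-butanoyl-3,5-dihydroxy-6,6-dimethylcyclohexa-2,4-dien-1-one) | CCCC(=O)C1=C(O)C=C(O)C(C)(C)C1=O | intermediate
8 | 2-butanoyl-4-[(dimethylamino)methyl]-3,5-dihydroxy-6,6-dimethylcyclohexa-2,4-dien-1-one (Mannich base) | CCCC(=O)C1=C(O)C(CN(C)C)=C(O)C(C)(C)C1=O | intermediate
9 | 2-butanoyl-3-hydroxy-6,6-dimethyl-4-methylidenecyclohex-2-ene-1,5-dione | CCCC(=O)C1=C(O)C(=C)C(=O)C(C)(C)C1=O | intermediate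
10 | albaspidin AB (2-acetyl-4-[(3-butanoyl-2,6-dihydroxy-5,5-dimethyl-4-oxocyclohexa-2,6-dien-1-yl)methyl]-3,5-dihydroxy-6,6-dimethylcyclohexa-2,4-dien-1-one) | CCCC(=O)C1=C(O)C(CC2=C(O)C(C)(C)C(=O)C(C(C)=O)=C2O)=C(O)C(C)(C)C1=O | target

**Step count and risks**

Total step count: 5. Longest linear sequence: 4 (steps 2, 3, 4, 5).

The three steps most likely to fail:

Step 1. The ring closure may stall at the open triketo ester, run through oxygen to a pyranone, or take the aldol course from the terminal methyl onto the C3 ketone and aromatise; the polyanion may also be acylated a second time at its free methyl terminus. The fallback for step 1 builds the ring without the acetyl group and adds it last. It sets out from 2: crossed Claisen condensation with the lithium enolate of acetone, made with lithium diisopropylamide in THF at −78 °C, should give methyl 2,2-dimethyl-3,5-dioxohexanoate F1 as the open diketo ester. Its dianion, made with 2.2 equiv of lithium diisopropylamide in THF at −78 °C and warmed to rt, should close by Dieckmann condensation through the terminal carbanion to filicinic acid F2 after acidification. Friedel–Crafts-type C-acetylation of the enolic ring carbon with Ac2O and BF3·OEt2 then comes back to the route at 4.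

Step 3. Ionisation of 5 at the C5 methylene may compete with ionisation at the C1 methyl, which would divert part of the material into the isomeric ring with an acetyl side chain and a ring ethyl group. The fallback for step 3 removes the competing site instead of relying on its lower acidity. It sets out from 2: the same NaH-mediated cyclocondensation in DME at reflux, run with commercial 1-cyclopropylbutane-1,3-dione in place of 5, should give cyclopropanecarbonylfilicinic acid F3 as the only ring isomer, because the cyclopropyl methine resists enolisation and leaves the methyl group as the single terminal site. Hydrogenolysis of the cyclopropane bond that starts at the carbon next to the carbonyl group, with H2 over Pd/C in EtOAc at rt, is a known opening of cyclopropyl ketones to n-propyl ketones and comes back to the route at 7.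

Step 5. The two halves may exchange by retro-Michael cleavage under the amine that is set free, or the transient methylidene trione may add to its own precursor or oligomerise before 4 captures it. The fallback for step 5 gives up the directed coupling and sets out from 4 and 7, bypassing 8: classical co-condensation of equimolar 4 and 7 with aqueous formaldehyde in dilute aqueous KOH at rt should give the mixed dimer in a statistical mixture with the two symmetrical dimers, and chromatographic separation comes back to the route at 10. This fallback makes no new compound.

**Further compounds**

F1 | step 1 | methyl 2,2-dimethyl-3,5-dioxohexanoate | COC(=O)C(C)(C)C(=O)CC(C)=O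
F2 | step 1 | filicinic acid | CC1(C)C(O)=CC(O)=CC1=O
F3 | step 3 | cyclopropanecarbonylfilicinic acid | O=C(C1CC1)C1=C(O)C=C(O)C(C)(C)C1=O
F0 | step 5 | none | none
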